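**Assumption:** the target SMILES has no stereocentre, so the compound is achiral and the single-enantiomer requirement needs no stereocontrol. Only carbon-skeleton compounds are numbered; simple reagents are given with SMILES on the reagent lines.

**Retrosynthetic overview**
1. Target 9 comes from hexamethoxyflavone 8 by peri-selective 5-O-demethylation (last step).
2. 8 comes from 3-iodoflavone 7 by copper-catalysed C3–OMe coupling.
3. Key step: 7 comes from ynone 6 by ICl-induced demethylative 6-endo-dig iodocyclisation. The pentamethoxyphenyl group is symmetric, so both ortho-OMe groups are equivalent and the 5,6,7,8-oxygen pattern cannot be misplaced.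
4. 6 comes from acid 3 and alkyne 4 by acyl Sonogashira coupling; 3 comes from 3,4,5-trimethoxybenzoic acid 1 by dibromination and double Ullmann methoxylation.
5. Ring order: rings A and B are bought as benzenes; ring C (the pyranone) is the only ring formed, in step 4.

**Route**

Step 1
Reactants: 1 3,4,5-trimethoxybenzoic acid
Product: 2 2,6-dibromo-3,4,5-trimethoxybenzoic acid
Conditions: Br2 (2.5 equiv), AcOH, rt→50 °C; aq. NaHSO3
Reagents that add atoms: bromine, BrBr
Why: Electrophilic aromatic bromination; the only two ring C–H positions are each ortho and para to a methoxy group, so exhaustive bromination can give only the symmetric dibromide.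

Step 2
Reactants: 2 2,6-dibromo-3,4,5-trimethoxybenzoic acid
Product: 3 2,3,4,5,6-pentamethoxybenzoic acid
Conditions: NaOMe (6 equiv), CuBr (20 mol%), MeOH/DMF, 110 °C, sealed, N2; then aq. HCl
Reagents that add atoms: sodium methoxide, [Na+].[O-]C
Why: Copper-catalysed Ullmann-type methoxylation of aryl bromides, assisted by the ortho-carboxylate (Hurtley-type ortho effect) and analogous to the classical dibromophenol-to-dimethoxyphenol exchange.

Step 3
Reactants: 3 2,3,4,5,6-pentamethoxybenzoic acid; 4 1-ethynyl-4-methoxybenzene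
Product: 6 1-(2,3,4,5,6-pentamethoxyphenyl)-3-(4-methoxyphenyl)prop-2-yn-1-one, via pentamethoxybenzoyl chloride 5 (not isolated)
Conditions: (COCl)2, cat. DMF, CH2Cl2, 0 °C→rt, evaporate; then 4, PdCl2(PPh3)2 (2 mol%), CuI (4 mol%), Et3N, THF, rt
Reagents that add atoms: none
Why: Acid chloride formation followed by acyl Sonogashira coupling (oxidative addition of ArCO–Cl, copper acetylide transmetalation, reductive elimination) at room temperature, where decarbonylation is slow.

Step 4
Reactants: 6 1-(2,3,4,5,6-pentamethoxyphenyl)-3-(4-methoxyphenyl)prop-2-yn-1-one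
Product: 7 3-iodo-5,6,7,8-tetramethoxy-2-(4-methoxyphenyl)-4H-chromen-4-one
Conditions: ICl (1.2 equiv), CH2Cl2, −78 °C→rt, dark; aq. Na2S2O3
Reagents that add atoms: iodine monochloride, ClI
Why: Larock-type electrophilic iodocyclisation; an ortho-OMe oxygen attacks the iodine-activated alkyne 6-endo-dig at the anisyl-bearing carbon and chloride removes the O-methyl group as MeCl, while the fully substituted A ring has no C–H to iodinate.

Step 5
Reactants: 7 3-iodo-5,6,7,8-tetramethoxy-2-(4-methoxyphenyl)-4H-chromen-4-one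
Product: 8 3,5,6,7,8-pentamethoxy-2-(4-methoxyphenyl)-4H-chromen-4-one
Conditions: MeOH (10 equiv), CuI (10 mol%), 3,4,7,8-tetramethyl-1,10-phenanthroline (20 mol%), Cs2CO3 (1.5 equiv), toluene, 4 Å MS, 80 °C, sealed tube
Reagents that add atoms: methanol, CO
Why: Proposed new method: a phenanthroline-ligated Cu(I) methoxide should oxidatively add the electron-poor C(sp2)–I bond of the α-iodo vinylogous ester and reductively eliminate the C3–OMe bond, with the C2 aryl group shielding the enone from methoxide conjugate addition; the closest known reactions are Cu/phenanthroline Ullmann-type couplings of aryl and vinyl iodides with aliphatic alcohols and O-arylation at C3 of 3-iodochromones.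

Step 6
Reactants: 8 3,5,6,7,8-pentamethoxy-2-(4-methoxyphenyl)-4H-chromen-4-one
Product: 9 5-hydroxy-3,6,7,8-tetramethoxy-2-(4-methoxyphenyl)-4H-chromen-4-one (5-hydroxyauranetin)
Conditions: BCl3 (1.5 equiv), CH2Cl2, −78→0 °C; aq. HCl work-up
Reagents that add atoms: none
Why: Chelation-controlled Lewis-acid ether cleavage; BCl3 on the C4 carbonyl reaches only the peri 5-OMe through a six-membered chelate, and the resulting boron chelate shuts down further cleavage (3-OMe would need a five-membered chelate).

**Compound list**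
1 | 3,4,5-trimethoxybenzoic acid | COc1cc(C(=O)O)cc(OC)c1OC | starting material
2 | 2,6-dibromo-3,4,5-trimethoxybenzoic acid | COc1c(Br)c(C(=O)O)c(Br)c(OC)c1OC | intermediate
3 | 2,3,4,5,6-pentamethoxybenzoic acid | COc1c(OC)c(OC)c(C(=O)O)c(OC)c1OC | intermediate
4 | 1-ethynyl-4-methoxybenzene (4-ethynylanisole) | COc1ccc(C#C)cc1 | starting material
5 | pentamethoxybenzoyl chloride | COc1c(OC)c(OC)c(C(=O)Cl)c(OC)c1OC | intermediate
6 | 1-(2,3,4,5,6-pentamethoxyphenyl)-3-(4-methoxyphenyl)prop-2-yn-1-one | COc1ccc(C#CC(=O)c2c(OC)c(OC)c(OC)c(OC)c2OC)cc1 | intermediate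
7 | 3-iodo-5,6,7,8-tetramethoxy-2-(4-methoxyphenyl)-4H-chromen-4-one | COc1ccc(-c2oc3c(OC)c(OC)c(OC)c(OC)c3c(=O)c2I)cc1 | intermediate
8 | 3,5,6,7,8-pentamethoxy-2-(4-methoxyphenyl)-4H-chromen-4-one | COc1ccc(-c2oc3c(OC)c(OC)c(OC)c(OC)c3c(=O)c2OC)cc1 | intermediate
9 | 5-hydroxy-3,6,7,8-tetramethoxy-2-(4-methoxyphenyl)-4H-chromen-4-one (5-hydroxyauranetin) | COc1ccc(-c2oc3c(OC)c(OC)c(OC)c(O)c3c(=O)c2OC)cc1 | target

**Totals:** 6 steps; longest linear sequence 6 steps (1 → 2 → 3 → 6 → 7 → 8 → 9).

**Three steps most likely to fail, with fallbacks**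

Step 5 is the riskiest, because the methoxylation of a 3-iodoflavone is unprecedented and hydrodeiodination or ring opening may compete. The fallback sets out from 7 and comes back at 8, replacing copper catalysis with a polar organometallic route through the flavonol. Iodine–magnesium exchange (i-PrMgCl·LiCl, THF, −40 °C) gives 3-(chloromagnesio)-5,6,7,8-tetramethoxy-2-(4-methoxyphenyl)-4H-chromen-4-one F5. Trapping with B(OMe)3 gives dimethyl [5,6,7,8-tetramethoxy-2-(4-methoxyphenyl)-4-oxo-4H-chromen-3-yl]boronate F6. Oxidation in the same pot (NaOH, H2O2, 0 °C) gives 3-hydroxy-5,6,7,8-tetramethoxy-2-(4-methoxyphenyl)-4H-chromen-4-one F7. O-Methylation (MeI, K2CO3, acetone, reflux) then gives 8.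

Step 2 is next, because each bromide is flanked by two substituents and methoxide can act as a hydride donor, giving hydrodebromination. The fallback sets out from 2 and comes back at 3, making the ring C–O bonds and the O–CH3 bonds in separate operations. Carboxylate-assisted copper-catalysed hydrolysis in water (CuSO4, pyridine, aq. NaOH, 95 °C, N2), where no reducing alkoxide is present, gives 2,6-dihydroxy-3,4,5-trimethoxybenzoic acid F1. Exhaustive methylation (Me2SO4, K2CO3, acetone, reflux) gives methyl 2,3,4,5,6-pentamethoxybenzoate F2. Saponification (KOH, aq. DMSO, 90 °C; then HCl) returns 3.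

Step 4 is third, because ICl may add across the alkyne without ring closure or iodinate the anisyl ring. The fallback sets out from 6 and comes back at 7, closing the ring as a phenol oxa-Michael addition and introducing iodine afterwards. Chelation-controlled mono-demethylation (BCl3, 1.1 equiv, CH2Cl2, −78→0 °C) gives 1-(2-hydroxy-3,4,5,6-tetramethoxyphenyl)-3-(4-methoxyphenyl)prop-2-yn-1-one F3; any β-chloroenone formed by HCl addition converges in the next operation. DMAP-catalysed 6-endo cyclisation (cat. DMAP, DMF, rt) gives 5,6,7,8-tetramethoxy-2-(4-methoxyphenyl)-4H-chromen-4-one F4 (tangeretin). Electrophilic C3 iodination (I2, CAN, MeCN, 60 °C) gives 7.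

**Further compounds**
F1 | step 2 | 2,6-dihydroxy-3,4,5-trimethoxybenzoic acid | COc1c(O)c(C(=O)O)c(O)c(OC)c1OC
F2 | step 2 | methyl 2,3,4,5,6-pentamethoxybenzoate | COC(=O)c1c(OC)c(OC)c(OC)c(OC)c1OC
F3 | step 4 | 1-(2-hydroxy-3,4,5,6-tetramethoxyphenyl)-3-(4-methoxyphenyl)prop-2-yn-1-one | COc1ccc(C#CC(=O)c2c(O)c(OC)c(OC)c(OC)c2OC)cc1
F4 | step 4 | 5,6,7,8-tetramethoxy-2-(4-methoxyphenyl)-4H-chromen-4-one (tangeretin) | COc1ccc(-c2cc(=O)c3c(OC)c(OC)c(OC)c(OC)c3o2)cc1
F5 | step 5 | 3-(chloromagnesio)-5,6,7,8-tetramethoxy-2-(4-methoxyphenyl)-4H-chromen-4-one | COc1ccc(-c2oc3c(OC)c(OC)c(OC)c(OC)c3c(=O)c2[Mg]Cl)cc1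
F6 | step 5 | dimethyl [5,6,7,8-tetramethoxy-2-(4-methoxyphenyl)-4-oxo-4H-chromen-3-yl]boronate | COc1ccc(-c2oc3c(OC)c(OC)c(OC)c(OC)c3c(=O)c2B(OC)OC)cc1
F7 | step 5 | 3-hydroxy-5,6,7,8-tetramethoxy-2-(4-methoxyphenyl)-4H-chromen-4-one | COc1ccc(-c2oc3c(OC)c(OC)c(OC)c(OC)c3c(=O)c2O)cc1
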